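**Retrosynthetic overview**

1. Target 24 comes from hydroxy ketone phthalide 23 by acetylation. 23 comes from resorcylate ester 21 by acid removal of all protecting groups, with closure of the lactone ring (O2–C1) last. 21 comes from phenol 20 by O-methylation.
2. The strategy rests on the benzene ring C3a–C4–C5–C6–C7–C7a of the phthalide: oxygen on C5 and C7 (meta to each other), the carboxyl carbon C1 on C7a and the carbinol carbon C3 on C3a. This ring is cut at C4–C3a and C7–C7a into diene 17 (C4–C7 with both oxygens) and (S)-4-silyloxy-2-ynoate 13 (C1, C7a, C3a, C3 and the chain).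
3. Ynoate 13 comes from aldehyde 9 by asymmetric methyl propiolate addition (sets C3, S). 9 comes from alkene 6 by hydroboration and oxidation. 6 comes from undec-10-enal by asymmetric addition of a ketal-bearing dialkylzinc (sets the side-chain carbinol, R).
4. Diene 17 comes from 1,1-dimethoxyethene by C-acetylation and enol silylation.
5. Ring order: benzene ring first (step 10), lactone ring second (step 12).

Key step: step 10

Assumption: the facial preferences quoted for the two ligand-controlled additions (steps 2 and 6) are those established for each catalyst class with simple aldehydes. The configuration of 5 and 12 is to be confirmed by Mosher ester analysis, and the ligand antipode is used should the assignment require it.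

**Route**

Step 1
Reactants: 1 2-(2-bromoethyl)-2-methyl-1,3-dioxolane
Product: 2 2-(2-iodoethyl)-2-methyl-1,3-dioxolane
Conditions: NaI, acetone, reflux, dark
Reagents that add atoms: sodium iodide, [Na+].[I-]
Why: Finkelstein halide exchange (SN2 at the primary carbon) is driven by precipitation of NaBr, and the neutral medium leaves the dioxolane intact.

Step 2
Reactants: 2 2-(2-iodoethyl)-2-methyl-1,3-dioxolane; 3 undec-10-enal
Product: 5 (3R)-1-(2-methyl-1,3-dioxolan-2-yl)tridec-12-en-3-ol, via dialkylzinc 4 (not isolated)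
Conditions: Et2Zn (neat), CuI (cat.), 50 °C, then volatiles removed in vacuo; Ti(OiPr)4, (1R,2R)-N,N'-(cyclohexane-1,2-diyl)bis(trifluoromethanesulfonamide) (8 mol%), PhMe, −20 °C, then 3; aq. NH4Cl
Reagents that add atoms: none
Why: Iodine–zinc exchange (Knochel type) gives the functionalized dialkylzinc, whose oxygen sits gamma to zinc and cannot eliminate, and its Ti(OiPr)4-promoted catalytic asymmetric addition under the (1R,2R)-bis(triflamide) ligand is expected to deliver the alkyl group to the Si face of the aldehyde, which sets the (R)-carbinol.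

Step 3
Reactants: 5 (3R)-1-(2-methyl-1,3-dioxolan-2-yl)tridec-12-en-3-ol
Product: 6 tert-butyldimethyl{[(3R)-1-(2-methyl-1,3-dioxolan-2-yl)tridec-12-en-3-yl]oxy}silane
Conditions: TBSCl, imidazole, DMF, rt
Reagents that add atoms: tert-butyldimethylsilyl chloride, CC(C)(C)[Si](C)(C)Cl
Why: Imidazole-promoted silylation of the secondary alcohol (Corey protocol) touches no bond at the stereocenter.

Step 4
Reactants: 6 tert-butyldimethyl{[(3R)-1-(2-methyl-1,3-dioxolan-2-yl)tridec-12-en-3-yl]oxy}silane
Product: 8 (11R)-11-(tert-butyldimethylsilyloxy)-13-(2-methyl-1,3-dioxolan-2-yl)tridecan-1-ol, via B-alkyl-9-borabicyclononane 7 (not isolated)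
Conditions: 9-borabicyclo[3.3.1]nonane (9-BBN), THF, 0 °C to rt; then aq. NaOH, H2O2, 0 °C to rt
Reagents that add atoms: hydrogen peroxide, OO (supplies the hydroxyl oxygen)
Why: Anti-Markovnikov hydroboration of the terminal alkene followed by oxidative C–B cleavage gives the primary alcohol, and silyl ether and ketal are inert to the borane and to basic peroxide.

Step 5
Reactants: 8 (11R)-11-(tert-butyldimethylsilyloxy)-13-(2-methyl-1,3-dioxolan-2-yl)tridecan-1-ol
Product: 9 (11R)-11-(tert-butyldimethylsilyloxy)-13-(2-methyl-1,3-dioxolan-2-yl)tridecanal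
Conditions: 2,2,6,6-tetramethylpiperidin-1-oxyl (10 mol%), PhI(OAc)2, CH2Cl2, rt
Reagents that add atoms: none
Why: Oxoammonium-mediated oxidation (TEMPO with PhI(OAc)2) stops at the aldehyde under nearly neutral conditions that spare the silyl ether and the ketal.

Step 6
Reactants: 9 (11R)-11-(tert-butyldimethylsilyloxy)-13-(2-methyl-1,3-dioxolan-2-yl)tridecanal; 10 methyl propiolate
Product: 12 methyl (4S,14R)-14-(tert-butyldimethylsilyloxy)-4-hydroxy-16-(2-methyl-1,3-dioxolan-2-yl)hexadec-2-ynoate, via ethyl(alkynyl)zinc 11 (not isolated)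
Conditions: (R)-BINOL (40 mol%), Et2Zn, HMPA, CH2Cl2, rt; then Ti(OiPr)4; then 9, rt; aq. NH4Cl
Reagents that add atoms: none
Why: BINOL–titanium-catalysed asymmetric alkynylzinc addition of the propiolate-derived zinc acetylide is expected, with the (R)-BINOLate complex, to deliver the alkynyl group to the Re face of the unbranched aldehyde and so set the (S)-carbinol under catalyst control, independent of the remote C14 center.

Step 7
Reactants: 12 methyl (4S,14R)-14-(tert-butyldimethylsilyloxy)-4-hydroxy-16-(2-methyl-1,3-dioxolan-2-yl)hexadec-2-ynoate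
Product: 13 methyl (4S,14R)-4,14-bis(tert-butyldimethylsilyloxy)-16-(2-methyl-1,3-dioxolan-2-yl)hexadec-2-ynoate
Conditions: TBSCl, imidazole, 4-(dimethylamino)pyridine (cat.), CH2Cl2, 0 °C to rt
Reagents that add atoms: tert-butyldimethylsilyl chloride, CC(C)(C)[Si](C)(C)Cl
Why: Silylation of the propargylic alcohol with a mild amine base avoids isomerization of the ynoate to an allenoate and leaves C4 untouched.

Step 8
Reactants: 14 1,1-dimethoxyethene
Product: 15 4,4-dimethoxybut-3-en-2-one
Conditions: AcCl, Et3N, Et2O, 0 °C to rt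
Reagents that add atoms: acetyl chloride, CC(=O)Cl
Why: C-acylation of the nucleophilic ketene acetal by the acid chloride, with loss of HCl to the amine, gives the push–pull acyl ketene acetal.

Step 9
Reactants: 15 4,4-dimethoxybut-3-en-2-one
Product: 17 1,1-dimethoxy-3-(trimethylsilyloxy)buta-1,3-diene, via lithium dienolate 16 (not isolated)
Conditions: LiN(iPr)2, THF, −78 °C; then Me3SiCl, −78 °C to rt; non-aqueous work-up, distillation
Reagents that add atoms: chlorotrimethylsilane, C[Si](C)(C)Cl
Why: Kinetic deprotonation of the only enolizable position (the methyl ketone) and O-silylation of the resulting enolate give the 2-silyloxydiene (silyl enol ether formation).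

Step 10
Reactants: 13 methyl (4S,14R)-4,14-bis(tert-butyldimethylsilyloxy)-16-(2-methyl-1,3-dioxolan-2-yl)hexadec-2-ynoate; 17 1,1-dimethoxy-3-(trimethylsilyloxy)buta-1,3-diene
Product: 20 methyl 4-hydroxy-2-methoxy-6-[(1S,11R)-1,11-bis(tert-butyldimethylsilyloxy)-13-(2-methyl-1,3-dioxolan-2-yl)tridecyl]benzoate, via cyclohexa-1,4-diene cycloadduct 18 (not isolated), via aryl trimethylsilyl ether 19 (not isolated)
Conditions: 17 (3 equiv), PhMe, 120 °C, sealed tube; then K2CO3 (cat.), MeOH, 0 °C
Reagents that add atoms: none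
Why: The donor-substituted diene 17 (HOMO) and the electron-poor triple bond of 13 (LUMO) are expected to join in a thermal normal-demand [4+2] cycloaddition in which bonding at the diene CH2 terminus runs ahead of bonding at the ketene-acetal carbon; the closest known reaction type is the resorcylate synthesis from 1,1-dialkoxy-3-silyloxybutadienes and acetylenic esters. The six-membered carbocycle is closed in this single intermolecular cycloaddition by the two new bonds C4–C3a and C7–C7a, giving cyclohexa-1,4-diene 18 with C7 as a dimethyl ketal carbon. Thermal 1,4-elimination of methanol (a C7 methoxy group and a C4 hydrogen) then aromatizes 18 to aryl silyl ether 19, and catalytic K2CO3 in methanol cleaves only the aryl O–SiMe3 bond to leave the C5 phenol. No stereocenter is created; the propargylic C3 center takes no part in bond formation and, with no Lewis acid or base present during the thermal stage, should neither epimerize nor eliminate, while the TBS ethers and the dioxolane tolerate heat and the brief methanolysis. The selectivity required is regiochemical: the largest HOMO coefficient of 17 lies on the unsubstituted CH2 terminus and the largest LUMO coefficient of 13 on the alkyne carbon beta to the ester, so CH2 bonds to the carbon bearing the silyloxyalkyl group (future C3a) and the dimethoxy carbon to the ester-bearing carbon (future C7a), which places the retained methoxy group ortho to the ester.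

Step 11
Reactants: 20 methyl 4-hydroxy-2-methoxy-6-[(1S,11R)-1,11-bis(tert-butyldimethylsilyloxy)-13-(2-methyl-1,3-dioxolan-2-yl)tridecyl]benzoate
Product: 21 methyl 2,4-dimethoxy-6-[(1S,11R)-1,11-bis(tert-butyldimethylsilyloxy)-13-(2-methyl-1,3-dioxolan-2-yl)tridecyl]benzoate
Conditions: MeI, K2CO3, acetone, reflux
Reagents that add atoms: iodomethane, CI
Why: Williamson O-methylation of the acidic phenol para to the ester proceeds with a weak base that does not affect silyl ethers, ketal or ester.

Step 12
Reactants: 21 methyl 2,4-dimethoxy-6-[(1S,11R)-1,11-bis(tert-butyldimethylsilyloxy)-13-(2-methyl-1,3-dioxolan-2-yl)tridecyl]benzoate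
Product: 23 (3S)-3-[(10R)-10-hydroxy-13-oxotetradecyl]-5,7-dimethoxy-2-benzofuran-1(3H)-one, via dihydroxy keto ester 22 (not isolated)
Conditions: 2 M aq. HCl, THF, 45 °C
Reagents that add atoms: water, O
Why: Aqueous acid hydrolyses both TBS ethers and the dioxolane, and the freed benzylic hydroxyl then attacks the ortho ester in a 5-exo-trig acid-catalysed lactonization that breaks no bond at C3, so the (S) configuration is retained; the benzylic carbon has only meta donors and an ortho acyl group, so ionization is not expected.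

Step 13
Reactants: 23 (3S)-3-[(10R)-10-hydroxy-13-oxotetradecyl]-5,7-dimethoxy-2-benzofuran-1(3H)-one
Product: 24 (3S)-3-[(10R)-10-acetoxy-13-oxotetradecyl]-5,7-dimethoxy-2-benzofuran-1(3H)-one
Conditions: Ac2O, pyridine, 4-(dimethylamino)pyridine (cat.), CH2Cl2, rt
Reagents that add atoms: acetic anhydride, CC(=O)OC(C)=O
Why: Nucleophile-catalysed acylation of the secondary alcohol, which reacts through its open hydroxy ketone form, leaves the configuration of the carbinol carbon untouched.

**Compound list**

1 | 2-(2-bromoethyl)-2-methyl-1,3-dioxolane | CC1(CCBr)OCCO1 | starting material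
2 | 2-(2-iodoethyl)-2-methyl-1,3-dioxolane | CC1(CCI)OCCO1 | intermediate
3 | undec-10-enal | C=CCCCCCCCCC=O | starting material
4 | bis[2-(2-methyl-1,3-dioxolan-2-yl)ethyl]zinc | CC1(CC[Zn]CCC2(C)OCCO2)OCCO1 | intermediate (not isolated)
5 | (3R)-1-(2-methyl-1,3-dioxolan-2-yl)tridec-12-en-3-ol | C=CCCCCCCCC[C@H](CCC1(C)OCCO1)O | intermediate
6 | tert-butyldimethyl{[(3R)-1-(2-methyl-1,3-dioxolan-2-yl)tridec-12-en-3-yl]oxy}silane | C=CCCCCCCCC[C@H](CCC1(C)OCCO1)O[Si](C)(C)C(C)(C)C | intermediate
7 | 9-[(11R)-11-(tert-butyldimethylsilyloxy)-13-(2-methyl-1,3-dioxolan-2-yl)tridecyl]-9-borabicyclo[3.3.1]nonane | C1CC2CCCC(C1)B2CCCCCCCCCC[C@H](CCC1(C)OCCO1)O[Si](C)(C)C(C)(C)C | intermediate (not isolated)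
8 | (11R)-11-(tert-butyldimethylsilyloxy)-13-(2-methyl-1,3-dioxolan-2-yl)tridecan-1-ol | OCCCCCCCCCC[C@H](CCC1(C)OCCO1)O[Si](C)(C)C(C)(C)C | intermediate
9 | (11R)-11-(tert-butyldimethylsilyloxy)-13-(2-methyl-1,3-dioxolan-2-yl)tridecanal | O=CCCCCCCCCC[C@H](CCC1(C)OCCO1)O[Si](C)(C)C(C)(C)C | intermediate
10 | methyl propiolate | COC(=O)C#C | starting material
11 | ethyl(3-methoxy-3-oxoprop-1-yn-1-yl)zinc | CC[Zn]C#CC(=O)OC | intermediate (not isolated)
12 | methyl (4S,14R)-14-(tert-butyldimethylsilyloxy)-4-hydroxy-16-(2-methyl-1,3-dioxolan-2-yl)hexadec-2-ynoate | COC(=O)C#C[C@H](CCCCCCCCC[C@H](CCC1(C)OCCO1)O[Si](C)(C)C(C)(C)C)O | intermediate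
13 | methyl (4S,14R)-4,14-bis(tert-butyldimethylsilyloxy)-16-(2-methyl-1,3-dioxolan-2-yl)hexadec-2-ynoate | COC(=O)C#C[C@H](CCCCCCCCC[C@H](CCC1(C)OCCO1)O[Si](C)(C)C(C)(C)C)O[Si](C)(C)C(C)(C)C | intermediate
14 | 1,1-dimethoxyethene | C=C(OC)OC | starting material
15 | 4,4-dimethoxybut-3-en-2-one | CC(=O)C=C(OC)OC | intermediate
16 | lithium 4,4-dimethoxybuta-1,3-dien-2-olate | C=C(O[Li])C=C(OC)OC | intermediate (not isolated)
17 | 1,1-dimethoxy-3-(trimethylsilyloxy)buta-1,3-diene | C=C(O[Si](C)(C)C)C=C(OC)OC | intermediate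
18 | methyl 6,6-dimethoxy-4-(trimethylsilyloxy)-2-[(1S,11R)-1,11-bis(tert-butyldimethylsilyloxy)-13-(2-methyl-1,3-dioxolan-2-yl)tridecyl]cyclohexa-1,4-diene-1-carboxylate | COC(=O)C1=C([C@H](CCCCCCCCC[C@H](CCC2(C)OCCO2)O[Si](C)(C)C(C)(C)C)O[Si](C)(C)C(C)(C)C)CC(O[Si](C)(C)C)=CC1(OC)OC | intermediate (not isolated)
19 | methyl 2-methoxy-4-(trimethylsilyloxy)-6-[(1S,11R)-1,11-bis(tert-butyldimethylsilyloxy)-13-(2-methyl-1,3-dioxolan-2-yl)tridecyl]benzoate | COC(=O)c1c(OC)cc(O[Si](C)(C)C)cc1[C@H](CCCCCCCCC[C@H](CCC2(C)OCCO2)O[Si](C)(C)C(C)(C)C)O[Si](C)(C)C(C)(C)C | intermediate (not isolated)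
20 | methyl 4-hydroxy-2-methoxy-6-[(1S,11R)-1,11-bis(tert-butyldimethylsilyloxy)-13-(2-methyl-1,3-dioxolan-2-yl)tridecyl]benzoate | COC(=O)c1c(OC)cc(O)cc1[C@H](CCCCCCCCC[C@H](CCC2(C)OCCO2)O[Si](C)(C)C(C)(C)C)O[Si](C)(C)C(C)(C)C | intermediate
21 | methyl 2,4-dimethoxy-6-[(1S,11R)-1,11-bis(tert-butyldimethylsilyloxy)-13-(2-methyl-1,3-dioxolan-2-yl)tridecyl]benzoate | COC(=O)c1c(OC)cc(OC)cc1[C@H](CCCCCCCCC[C@H](CCC2(C)OCCO2)O[Si](C)(C)C(C)(C)C)O[Si](C)(C)C(C)(C)C | intermediate
22 | methyl 2-[(1S,11R)-1,11-dihydroxy-14-oxopentadecyl]-4,6-dimethoxybenzoate | COC(=O)c1c(OC)cc(OC)cc1[C@H](CCCCCCCCC[C@H](CCC(C)=O)O)O | intermediate (not isolated)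
23 | (3S)-3-[(10R)-10-hydroxy-13-oxotetradecyl]-5,7-dimethoxy-2-benzofuran-1(3H)-one | COc1cc(OC)c2c(c1)[C@H](CCCCCCCCC[C@H](CCC(C)=O)O)OC2=O | intermediate
24 | (3S)-3-[(10R)-10-acetoxy-13-oxotetradecyl]-5,7-dimethoxy-2-benzofuran-1(3H)-one | COc1cc(OC)c2c(c1)[C@H](CCCCCCCCC[C@H](CCC(C)=O)OC(C)=O)OC2=O | target

**Step count**

Total: 13 steps. Longest linear sequence: 11 steps (steps 1–7 and 10–13); the diene branch (steps 8–9) is 2 steps.

**Steps most likely to fail**

Step 10 (key cycloaddition). The cycloaddition may stall because the propargylic silyloxy group shields the alkyne carbon that must bond to the diene terminus. Diene 17 may also decompose thermally faster than it adds, or aromatization may stay incomplete. The fallback sets out from ynoate 13 and returns at dimethyl ether 21, so step 11 falls away. It is an Alder–Rickert sequence. Commercial 1,5-dimethoxycyclohexa-1,4-diene (COC1=CCC=C(OC)C1) is conjugated with KOtBu in DMSO to 1,3-dimethoxycyclohexa-1,3-diene F1. Heating F1 with 13 (neat or in mesitylene, about 160 °C) should give, with the same polarity-controlled regiochemistry, the bicyclo[2.2.2]octa-2,5-diene adduct F2 as a mixture of bridgehead diastereomers that is not isolated. F2 extrudes ethene by retro-Diels–Alder reaction and gives 21 with both methoxy groups already in place.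

Step 6 (asymmetric propiolate addition). Facial selectivity may be poor with an unbranched, enolizable aldehyde, and ethyl transfer or ester exchange at titanium may compete. The fallback sets out from aldehyde 9 and methyl propiolate 10 and returns at alcohol 12. Methyl propiolate is lithiated with LiN(SiMe3)2 in THF at −78 °C to lithium 3-methoxy-3-oxoprop-1-yn-1-ide F3. F3 adds to 9 without selectivity to give the C4-epimeric mixture of methyl (14R)-14-(tert-butyldimethylsilyloxy)-4-hydroxy-16-(2-methyl-1,3-dioxolan-2-yl)hexadec-2-ynoate F4. Dess–Martin oxidation converts F4 into methyl (14R)-14-(tert-butyldimethylsilyloxy)-16-(2-methyl-1,3-dioxolan-2-yl)-4-oxohexadec-2-ynoate F5. Midland reduction of this 4-oxo-2-ynoate with (S)-Alpine-Borane (B-isopinocampheyl-9-borabicyclo[3.3.1]nonane from (−)-α-pinene), a reagent class known to reduce such keto ynoates, should give the (4S)-alcohol 12.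

Step 2 (dialkylzinc formation and addition). The iodine–zinc exchange may be incomplete, or enantioselectivity in the alkyl transfer to an unbranched aliphatic aldehyde may be low. The fallback sets out from commercial hex-5-en-2-one (CC(=O)CCC=C) and returns at alcohol 5. Ketalization with ethylene glycol and TsOH gives 2-(but-3-en-1-yl)-2-methyl-1,3-dioxolane F6. Buffered mCPBA epoxidation gives racemic 2-methyl-2-[2-(oxiran-2-yl)ethyl]-1,3-dioxolane F7. Hydrolytic kinetic resolution with (S,S)-N,N'-bis(3,5-di-tert-butylsalicylidene)cyclohexane-1,2-diaminocobalt acetate, (S,S)-(salen)Co(OAc), trivalent cobalt, the antipode expected to hydrolyse the (R)-epoxide, leaves (2S)-2-[2-(2-methyl-1,3-dioxolan-2-yl)ethyl]oxirane F8. Opening of F8 at its terminal carbon with non-8-en-1-ylmagnesium bromide F9 (from 9-bromonon-1-ene, C=CCCCCCCCBr, and Mg) under CuI catalysis in THF at −30 °C gives 5; the C–O bond of the stereocenter is not touched.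

**Further compounds**

F1 | step 10 | 1,3-dimethoxycyclohexa-1,3-diene | COC1=CC(OC)=CCC1
F2 | step 10 | methyl 1,5-dimethoxy-3-[(1S,11R)-1,11-bis(tert-butyldimethylsilyloxy)-13-(2-methyl-1,3-dioxolan-2-yl)tridecyl]bicyclo[2.2.2]octa-2,5-diene-2-carboxylate (bridgehead diastereomers) | COC(=O)C1=C([C@H](CCCCCCCCC[C@H](CCC3(C)OCCO3)O[Si](C)(C)C(C)(C)C)O[Si](C)(C)C(C)(C)C)C2CCC1(OC)C=C2OC
F3 | step 6 | lithium 3-methoxy-3-oxoprop-1-yn-1-ide | [Li]C#CC(=O)OC
F4 | step 6 | methyl (14R)-14-(tert-butyldimethylsilyloxy)-4-hydroxy-16-(2-methyl-1,3-dioxolan-2-yl)hexadec-2-ynoate (C4 epimers) | COC(=O)C#CC(O)CCCCCCCCC[C@H](CCC1(C)OCCO1)O[Si](C)(C)C(C)(C)C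
F5 | step 6 | methyl (14R)-14-(tert-butyldimethylsilyloxy)-16-(2-methyl-1,3-dioxolan-2-yl)-4-oxohexadec-2-ynoate | COC(=O)C#CC(=O)CCCCCCCCC[C@H](CCC1(C)OCCO1)O[Si](C)(C)C(C)(C)C
F6 | step 2 | 2-(but-3-en-1-yl)-2-methyl-1,3-dioxolane | C=CCCC1(C)OCCO1
F7 | step 2 | racemic 2-methyl-2-[2-(oxiran-2-yl)ethyl]-1,3-dioxolane | CC1(CCC2CO2)OCCO1
F8 | step 2 | (2S)-2-[2-(2-methyl-1,3-dioxolan-2-yl)ethyl]oxirane | C1[C@H](CCC2(C)OCCO2)O1
F9 | step 2 | non-8-en-1-ylmagnesium bromide | C=CCCCCCCC[Mg]Br
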